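**Strategy.** Everything rests on reading the dihydropyran as a rearranged furan: O1, C2 with its two methyls, C3, C4, C5 with the cyclohexyl ring and C6 with its methyl are the carbinol oxygen, the carbinol carbon and furan C2–C5 of a 2-(2-furyl)propan-2-ol. One anodic oxidation with acid work-up dearomatises the furan and closes the six-membered ring through O1–C6, delivering C3 as a ketone for the later bromide and C4=C5/C6–OH for the enol ether. The precursor is furan 15, which already carries the (1S,3S,4S)-bromochlorocyclohexyl ring, built from (S)-limonene by a stereospecific bromine shift with chloride capture, and whose acid-labile carbinol is made last from a furoate.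

Key step: step 10

Remark: stereocentres that are destroyed later (carbinol carbon of 10, C4 of 13, the ketal carbons of 16, C6 of 18–23, C5 of 20–23) are carried as mixtures and are left undefined in the SMILES.

Step 1
Reactants: 1 (S)-(−)-limonene
Product: 4 (1R,2R,4S)-1-methyl-4-(prop-1-en-2-yl)cyclohexane-1,2-diol, via cis-limonene oxide 2 (not isolated), via trans-limonene oxide 3 (not isolated)
Conditions: mCPBA (1.0 equiv), CH2Cl2, 0 °C; then 1% aq H2SO4, acetone, 0 → 20 °C
Reagents that add atoms: 3-chloroperoxybenzoic acid, OOC(=O)c1cccc(Cl)c1; water, O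
Why: Prilezhaev epoxidation is selective for the trisubstituted ring alkene, and acid-catalysed trans-diaxial (Fürst–Plattner) hydrolysis opens the cis-oxide at the tertiary and the trans-oxide at the secondary carbon, so both epoxides should converge on the one diaxial diol, whose two new centres are fixed relative to the untouched C4.

Step 2
Reactants: 4 (1R,2R,4S)-1-methyl-4-(prop-1-en-2-yl)cyclohexane-1,2-diol
Product: 5 (1R,2R,5S)-2-bromo-2-methyl-5-(prop-1-en-2-yl)cyclohexan-1-ol
Conditions: 48% aq HBr (3 equiv), CH2Cl2, 0 °C, short contact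
Reagents that add atoms: hydrogen bromide, Br
Why: SN1 substitution of the tertiary hydroxyl only, assisted by the anti vicinal hydroxyl through the protonated cis-epoxide, should return bromide axially on the face the hydroxyl left (retention at the tertiary carbon), while the secondary alcohol does not ionise.

Step 3
Reactants: 5 (1R,2R,5S)-2-bromo-2-methyl-5-(prop-1-en-2-yl)cyclohexan-1-ol
Product: 7 (1S,2S,4S)-2-bromo-1-chloro-1-methyl-4-(prop-1-en-2-yl)cyclohexane, via bromohydrin mesylate 6 (not isolated)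
Conditions: MsCl, Et3N, CH2Cl2, −30 °C; then Et4NCl (5 equiv), MeCN, −30 → 20 °C
Reagents that add atoms: methanesulfonyl chloride, CS(=O)(=O)Cl (retained in 6 only); tetraethylammonium chloride, CC[N+](CC)(CC)CC.[Cl-]
Why: Sulfonate ionisation with neighbouring-group participation by the anti-periplanar tertiary bromine (1,2-bromine shift through an unsymmetrical bromonium ion) and Markovnikov capture of chloride at the tertiary carbon anti to bromine should invert both carbons, placing Br cis and Cl trans to the side chain with the methyl axial.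

Step 4
Reactants: 7 (1S,2S,4S)-2-bromo-1-chloro-1-methyl-4-(prop-1-en-2-yl)cyclohexane
Product: 8 2-[(1S,3S,4S)-3-bromo-4-chloro-4-methylcyclohexyl]prop-2-enal
Conditions: SeO2 (1.2 equiv), 1,4-dioxane, trace H2O, 80 °C
Reagents that add atoms: selenium dioxide, O=[Se]=O
Why: Riley allylic oxidation (ene reaction then [2,3]-sigmatropic shift) attacks the methyl of the 1,1-disubstituted alkene in preference to the ring methine, and the equatorial halides have no anti-periplanar hydrogen for elimination.

Step 5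
Reactants: 8 2-[(1S,3S,4S)-3-bromo-4-chloro-4-methylcyclohexyl]prop-2-enal; 9 methylmagnesium bromide
Product: 10 3-[(1S,3S,4S)-3-bromo-4-chloro-4-methylcyclohexyl]but-3-en-2-ol
Conditions: MeMgBr (1.2 equiv), THF, −78 °C; aq NH4Cl
Reagents that add atoms: methylmagnesium bromide 9, C[Mg]Br
Why: 1,2-Grignard addition to the enal is fast at −78 °C, where the alkyl halides are inert, and the uncontrolled carbinol centre is removed in step 6.

Step 6
Reactants: 10 3-[(1S,3S,4S)-3-bromo-4-chloro-4-methylcyclohexyl]but-3-en-2-ol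
Product: 11 3-[(1S,3S,4S)-3-bromo-4-chloro-4-methylcyclohexyl]but-3-en-2-one
Conditions: Dess–Martin periodinane, NaHCO3, CH2Cl2, 0 → 20 °C
Reagents that add atoms: none
Why: Dess–Martin oxidation of the allylic alcohol under buffered neutral conditions should give the α-methylene ketone without moving the double bond.

Step 7
Reactants: 11 3-[(1S,3S,4S)-3-bromo-4-chloro-4-methylcyclohexyl]but-3-en-2-one; 12 ethyl glyoxylate
Product: 13 ethyl 4-[(1S,3S,4S)-3-bromo-4-chloro-4-methylcyclohexyl]-2,5-dioxohexanoate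
Conditions: 3-benzyl-5-(2-hydroxyethyl)-4-methylthiazolium chloride (20 mol %), Et3N (30 mol %), 1,4-dioxane, 70 °C
Reagents that add atoms: ethyl glyoxylate 12, CCOC(=O)C=O
Why: Stetter reaction, in which the thiazolylidene turns the unhindered glyoxylate into an acyl-anion equivalent that adds to the unsubstituted β-carbon of the enone; the new centre α to the ketone is uncontrolled and disappears in step 8.

Step 8
Reactants: 13 ethyl 4-[(1S,3S,4S)-3-bromo-4-chloro-4-methylcyclohexyl]-2,5-dioxohexanoate
Product: 14 ethyl 4-[(1S,3S,4S)-3-bromo-4-chloro-4-methylcyclohexyl]-5-methylfuran-2-carboxylate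
Conditions: p-TsOH·H2O (10 mol %), toluene, 4 Å MS, 80 °C
Reagents that add atoms: none
Why: Paal–Knorr cyclodehydration of the 1,4-dicarbonyl unit gives an ester-deactivated furan that tolerates the acid, and the trans-diequatorial halides lack the anti-periplanar arrangement needed for elimination or bromine participation.

Step 9
Reactants: 14 ethyl 4-[(1S,3S,4S)-3-bromo-4-chloro-4-methylcyclohexyl]-5-methylfuran-2-carboxylate; 9 methylmagnesium bromide
Product: 15 2-{4-[(1S,3S,4S)-3-bromo-4-chloro-4-methylcyclohexyl]-5-methylfuran-2-yl}propan-2-ol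
Conditions: MeMgBr (3 equiv), THF, −20 → 0 °C; aq NH4Cl
Reagents that add atoms: methylmagnesium bromide 9, C[Mg]Br
Why: Double Grignard addition to the ester gives the tertiary furyl carbinol after the acidic step 8, so this acid-labile group never meets acid before the key step.

Step 10
Reactants: 15 2-{4-[(1S,3S,4S)-3-bromo-4-chloro-4-methylcyclohexyl]-5-methylfuran-2-yl}propan-2-ol
Product: 18 5-[(1S,3S,4S)-3-bromo-4-chloro-4-methylcyclohexyl]-6-hydroxy-2,2,6-trimethyl-2H-pyran-3(6H)-one, via dimethoxydihydrofuran 16 (not isolated), via cis-enedione 17 (not isolated)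
Conditions: undivided cell, graphite anode, Pt cathode, Et4NOTs (0.05 M), MeOH, −10 °C, constant current, 2.2 F mol−1; then 0.1 M H2SO4, THF/H2O, 20 °C
Reagents that add atoms: methanol, CO (retained in 16 only); water, O
Why: At the anode the electron-rich trialkylfuran loses two electrons and takes up methanol at both α-carbons to give 16, and aqueous acid hydrolyses both ketal carbons to the cis-enedione 17, whose tertiary hydroxyl adds to the methyl ketone to form O1–C6. This is the electrochemical form of the Achmatowicz rearrangement (anodic Clauson-Kaas methoxylation of a 2-furylcarbinol followed by acid rearrangement). The pyranone ring closes by 6-exo-trig addition of the carbinol oxygen to the ketone carbonyl. The only new stereocentre is the hemiketal carbon C6, which equilibrates under the acidic conditions and is erased in step 15. The step needs oxidation of the furan alone beside C–Br, C–Cl and the tertiary alcohol; the low oxidation potential of the furan, the metered charge and a platinum cathode, at which methanol and not the alkyl halides is reduced, should secure this.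

Step 11
Reactants: 18 5-[(1S,3S,4S)-3-bromo-4-chloro-4-methylcyclohexyl]-6-hydroxy-2,2,6-trimethyl-2H-pyran-3(6H)-one
Product: 19 5-[(1S,3S,4S)-3-bromo-4-chloro-4-methylcyclohexyl]-6-methoxy-2,2,6-trimethyl-2H-pyran-3(6H)-one
Conditions: HC(OMe)3, MeOH, PPTS (10 mol %), 20 °C
Reagents that add atoms: trimethyl orthoformate, COC(OC)OC
Why: Acid-catalysed ketal exchange through the ring oxocarbenium ion (Fischer-type glycosidation) locks the ring closed, so that the two carbonyl groups can no longer interchange through the open chain.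

Step 12
Reactants: 19 5-[(1S,3S,4S)-3-bromo-4-chloro-4-methylcyclohexyl]-6-methoxy-2,2,6-trimethyl-2H-pyran-3(6H)-one
Product: 20 5-[(1S,3S,4S)-3-bromo-4-chloro-4-methylcyclohexyl]-6-methoxy-2,2,6-trimethyldihydro-2H-pyran-3(4H)-one
Conditions: Cu(OAc)2·H2O (5 mol %), 1,2-bis(diphenylphosphino)benzene (5 mol %), (EtO)2MeSiH, t-BuOH, toluene, 20 °C
Reagents that add atoms: none
Why: Phosphine-ligated copper hydride conjugate reduction delivers hydride to C5 of the enone and tolerates alkyl bromides and chlorides; the C5 centre is uncontrolled and is removed in step 15.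

Step 13
Reactants: 20 5-[(1S,3S,4S)-3-bromo-4-chloro-4-methylcyclohexyl]-6-methoxy-2,2,6-trimethyldihydro-2H-pyran-3(4H)-one
Product: 21 (3S)-5-[(1S,3S,4S)-3-bromo-4-chloro-4-methylcyclohexyl]-6-methoxy-2,2,6-trimethyltetrahydro-2H-pyran-3-ol
Conditions: (R)-Me-CBS oxazaborolidine (20 mol %), BH3·SMe2, THF, −20 °C; MeOH
Reagents that add atoms: none
Why: Corey–Bakshi–Shibata reduction, in which the catalyst should direct hydride to one face of the ketone by distinguishing the quaternary C2 (large) from C4H2 (small), setting (3S) whatever the configuration at C5 and C6.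

Step 14
Reactants: 21 (3S)-5-[(1S,3S,4S)-3-bromo-4-chloro-4-methylcyclohexyl]-6-methoxy-2,2,6-trimethyltetrahydro-2H-pyran-3-ol
Product: 23 (3R)-3-bromo-5-[(1S,3S,4S)-3-bromo-4-chloro-4-methylcyclohexyl]-6-methoxy-2,2,6-trimethyltetrahydro-2H-pyran, via triflate 22 (not isolated)
Conditions: Tf2O, pyridine, CH2Cl2, −40 °C; then Bu4NBr, toluene, −20 → 20 °C
Reagents that add atoms: trifluoromethanesulfonic anhydride, O=S(=O)(OS(=O)(=O)C(F)(F)F)C(F)(F)F (retained in 22 only); tetrabutylammonium bromide, CCCC[N+](CCCC)(CCCC)CCCC.[Br-]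
Why: SN2 displacement of the triflate by bromide with inversion converts (3S)-OH into (3R)-Br, the β-ring oxygen slowing ionisation so that direct substitution should be the main path.

Step 15
Reactants: 23 (3R)-3-bromo-5-[(1S,3S,4S)-3-bromo-4-chloro-4-methylcyclohexyl]-6-methoxy-2,2,6-trimethyltetrahydro-2H-pyran
Product: 24 laucapyranoid A, (3R)-3-bromo-5-[(1S,3S,4S)-3-bromo-4-chloro-4-methylcyclohexyl]-2,2,6-trimethyl-3,4-dihydro-2H-pyran
Conditions: PPTS (10 mol %), toluene, 5 Å MS, 80 °C
Reagents that add atoms: none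
Why: Acid-catalysed E1 loss of methanol through the ring oxocarbenium ion under thermodynamic control should give the tetrasubstituted endocyclic C5=C6 enol ether, erasing the C5 and C6 centres and leaving C3 and the cyclohexane centres untouched.

**Compound list**

1 | (S)-(−)-limonene, (4S)-1-methyl-4-(prop-1-en-2-yl)cyclohex-1-ene | CC(=C)[C@H]1CCC(C)=CC1 | starting material
2 | cis-(1S,2R,4S)-limonene 1,2-oxide (not isolated) | CC(=C)[C@H]1CC[C@]2(C)O[C@@H]2C1 | intermediate
3 | trans-(1R,2S,4S)-limonene 1,2-oxide (not isolated) | CC(=C)[C@H]1CC[C@@]2(C)O[C@H]2C1 | intermediate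
4 | (1R,2R,4S)-1-methyl-4-(prop-1-en-2-yl)cyclohexane-1,2-diol | CC(=C)[C@H]1CC[C@@](C)(O)[C@H](O)C1 | intermediate
5 | (1R,2R,5S)-2-bromo-2-methyl-5-(prop-1-en-2-yl)cyclohexan-1-ol | CC(=C)[C@H]1CC[C@@](C)(Br)[C@H](O)C1 | intermediate
6 | (1R,2R,5S)-2-bromo-2-methyl-5-(prop-1-en-2-yl)cyclohexyl methanesulfonate (not isolated) | CC(=C)[C@H]1CC[C@@](C)(Br)[C@H](OS(C)(=O)=O)C1 | intermediate
7 | (1S,2S,4S)-2-bromo-1-chloro-1-methyl-4-(prop-1-en-2-yl)cyclohexane | CC(=C)[C@H]1CC[C@](C)(Cl)[C@@H](Br)C1 | intermediate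
8 | 2-[(1S,3S,4S)-3-bromo-4-chloro-4-methylcyclohexyl]prop-2-enal | C=C(C=O)[C@H]1CC[C@](C)(Cl)[C@@H](Br)C1 | intermediate
9 | methylmagnesium bromide | C[Mg]Br | starting material
10 | 3-[(1S,3S,4S)-3-bromo-4-chloro-4-methylcyclohexyl]but-3-en-2-ol (carbinol epimers) | CC(O)C(=C)[C@H]1CC[C@](C)(Cl)[C@@H](Br)C1 | intermediate
11 | 3-[(1S,3S,4S)-3-bromo-4-chloro-4-methylcyclohexyl]but-3-en-2-one | CC(=O)C(=C)[C@H]1CC[C@](C)(Cl)[C@@H](Br)C1 | intermediate
12 | ethyl glyoxylate | CCOC(=O)C=O | starting material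
13 | ethyl 4-[(1S,3S,4S)-3-bromo-4-chloro-4-methylcyclohexyl]-2,5-dioxohexanoate (C4 epimers) | CCOC(=O)C(=O)CC(C(C)=O)[C@H]1CC[C@](C)(Cl)[C@@H](Br)C1 | intermediate
14 | ethyl 4-[(1S,3S,4S)-3-bromo-4-chloro-4-methylcyclohexyl]-5-methylfuran-2-carboxylate | CCOC(=O)c1cc([C@H]2CC[C@](C)(Cl)[C@@H](Br)C2)c(C)o1 | intermediate
15 | 2-{4-[(1S,3S,4S)-3-bromo-4-chloro-4-methylcyclohexyl]-5-methylfuran-2-yl}propan-2-ol | CC(C)(O)c1cc([C@H]2CC[C@](C)(Cl)[C@@H](Br)C2)c(C)o1 | intermediate
16 | 2-{4-[(1S,3S,4S)-3-bromo-4-chloro-4-methylcyclohexyl]-2,5-dimethoxy-5-methyl-2,5-dihydrofuran-2-yl}propan-2-ol (not isolated, isomer mixture) | COC1(C)OC(OC)(C=C1[C@H]2CC[C@](C)(Cl)[C@@H](Br)C2)C(C)(C)O | intermediate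
17 | (3Z)-3-[(1S,3S,4S)-3-bromo-4-chloro-4-methylcyclohexyl]-6-hydroxy-6-methylhept-3-ene-2,5-dione (not isolated) | CC(=O)/C(=C\C(=O)C(C)(C)O)[C@H]1CC[C@](C)(Cl)[C@@H](Br)C1 | intermediate
18 | 5-[(1S,3S,4S)-3-bromo-4-chloro-4-methylcyclohexyl]-6-hydroxy-2,2,6-trimethyl-2H-pyran-3(6H)-one (equilibrating anomers) | CC1(O)OC(C)(C)C(=O)C=C1[C@H]2CC[C@](C)(Cl)[C@@H](Br)C2 | intermediate
19 | 5-[(1S,3S,4S)-3-bromo-4-chloro-4-methylcyclohexyl]-6-methoxy-2,2,6-trimethyl-2H-pyran-3(6H)-one | COC1(C)OC(C)(C)C(=O)C=C1[C@H]2CC[C@](C)(Cl)[C@@H](Br)C2 | intermediate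
20 | 5-[(1S,3S,4S)-3-bromo-4-chloro-4-methylcyclohexyl]-6-methoxy-2,2,6-trimethyldihydro-2H-pyran-3(4H)-one | COC1(C)OC(C)(C)C(=O)CC1[C@H]2CC[C@](C)(Cl)[C@@H](Br)C2 | intermediate
21 | (3S)-5-[(1S,3S,4S)-3-bromo-4-chloro-4-methylcyclohexyl]-6-methoxy-2,2,6-trimethyltetrahydro-2H-pyran-3-ol | COC1(C)OC(C)(C)[C@@H](O)CC1[C@H]2CC[C@](C)(Cl)[C@@H](Br)C2 | intermediate
22 | (3S)-5-[(1S,3S,4S)-3-bromo-4-chloro-4-methylcyclohexyl]-6-methoxy-2,2,6-trimethyltetrahydro-2H-pyran-3-yl trifluoromethanesulfonate (not isolated) | COC1(C)OC(C)(C)[C@@H](OS(=O)(=O)C(F)(F)F)CC1[C@H]2CC[C@](C)(Cl)[C@@H](Br)C2 | intermediate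
23 | (3R)-3-bromo-5-[(1S,3S,4S)-3-bromo-4-chloro-4-methylcyclohexyl]-6-methoxy-2,2,6-trimethyltetrahydro-2H-pyran | COC1(C)OC(C)(C)[C@H](Br)CC1[C@H]2CC[C@](C)(Cl)[C@@H](Br)C2 | intermediate
24 | laucapyranoid A | CC1=C([C@H]2CC[C@](C)(Cl)[C@@H](Br)C2)C[C@@H](Br)C(C)(C)O1 | target

**Count.** Total steps: 15. Longest linear sequence: 15 steps (1 → 24); the route is linear, with 9 and 12 as bought building blocks.

**Steps most likely to fail**

1. Step 3. The bromonium/chloride ion pair may collapse at the secondary carbon (the trans-diaxial mode) or lose a proton, instead of taking chloride at the tertiary carbon. Direct anti bromochlorination of the limonene double bond is no way out, since it would give the trans-diaxial array with both halogen-bearing carbons epimeric to the target. Fallback: setting out from bromohydrin 5, thionyl chloride and pyridine in ether at 0 °C, where chloride is returned within the ion pair, are used on purpose to make the trans-diaxial regioisomer (1R,2R,4S)-1-bromo-2-chloro-1-methyl-4-(prop-1-en-2-yl)cyclohexane F1. F1 is then heated (MeCN, 80 °C) to equilibrate it with 7 by the diaxial-to-diequatorial 1,2-interchange of vicinal halogens (dyotropic rearrangement, known for steroidal and cyclohexane bromochlorides); 7 is separated and F1 recycled. The fallback comes back to the route at 7.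

2. Step 14. Substitution at a secondary carbon next to the quaternary C2 may be too slow, so that elimination towards C4, ring contraction by participation of the ring oxygen, or capture of C3 by the ketal methoxy oxygen take over. Fallback: setting out from ketone 20, reduction with the (S)-configured CBS catalyst gives (3R)-5-[(1S,3S,4S)-3-bromo-4-chloro-4-methylcyclohexyl]-6-methoxy-2,2,6-trimethyltetrahydro-2H-pyran-3-ol F3, which is converted (MsCl, Et3N) into its methanesulfonate F4. Mild aqueous acid (PPTS, acetone/H2O) removes the ketal and gives the open hydroxy ketone (5R)-3-[(1S,3S,4S)-3-bromo-4-chloro-4-methylcyclohexyl]-6-hydroxy-6-methyl-2-oxoheptan-5-yl methanesulfonate F5. Its tertiary alkoxide (K2CO3, MeOH) closes the epoxide 3-[(1S,3S,4S)-3-bromo-4-chloro-4-methylcyclohexyl]-4-[(2S)-3,3-dimethyloxiran-2-yl]butan-2-one F6 with inversion at C3. Bromide (Li2NiBr4, THF) opens the epoxide at the secondary carbon with a second inversion to (5R)-5-bromo-3-[(1S,3S,4S)-3-bromo-4-chloro-4-methylcyclohexyl]-6-hydroxy-6-methylheptan-2-one F7. Acid-catalysed cyclodehydration of this δ-hydroxy ketone (PPTS, toluene, 5 Å MS, 80 °C) closes the enol ether, and the fallback comes back at target 24.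

3. Step 7. Acyl-anion transfer may fail because self-condensation of the glyoxylate or polymerisation of the α-methylene ketone outruns conjugate addition. Fallback: setting out from enone 11, base-catalysed Michael addition of ethyl nitroacetate (Et3N, THF, 20 °C) gives ethyl 4-[(1S,3S,4S)-3-bromo-4-chloro-4-methylcyclohexyl]-2-nitro-5-oxohexanoate F2. An oxidative Nef reaction of its nitronate (K2CO3, MeOH; then dimethyldioxirane, acetone, 0 °C) gives the α-keto ester, and the fallback comes back at 13.

**Further compounds**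

F1 | step 3 | (1R,2R,4S)-1-bromo-2-chloro-1-methyl-4-(prop-1-en-2-yl)cyclohexane | CC(=C)[C@H]1CC[C@@](C)(Br)[C@H](Cl)C1
F2 | step 7 | ethyl 4-[(1S,3S,4S)-3-bromo-4-chloro-4-methylcyclohexyl]-2-nitro-5-oxohexanoate | CCOC(=O)C([N+](=O)[O-])CC(C(C)=O)[C@H]1CC[C@](C)(Cl)[C@@H](Br)C1
F3 | step 14 | (3R)-5-[(1S,3S,4S)-3-bromo-4-chloro-4-methylcyclohexyl]-6-methoxy-2,2,6-trimethyltetrahydro-2H-pyran-3-ol | COC1(C)OC(C)(C)[C@H](O)CC1[C@H]2CC[C@](C)(Cl)[C@@H](Br)C2
F4 | step 14 | (3R)-5-[(1S,3S,4S)-3-bromo-4-chloro-4-methylcyclohexyl]-6-methoxy-2,2,6-trimethyltetrahydro-2H-pyran-3-yl methanesulfonate | COC1(C)OC(C)(C)[C@H](OS(C)(=O)=O)CC1[C@H]2CC[C@](C)(Cl)[C@@H](Br)C2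
F5 | step 14 | (5R)-3-[(1S,3S,4S)-3-bromo-4-chloro-4-methylcyclohexyl]-6-hydroxy-6-methyl-2-oxoheptan-5-yl methanesulfonate | CC(=O)C(C[C@@H](OS(C)(=O)=O)C(C)(C)O)[C@H]1CC[C@](C)(Cl)[C@@H](Br)C1
F6 | step 14 | 3-[(1S,3S,4S)-3-bromo-4-chloro-4-methylcyclohexyl]-4-[(2S)-3,3-dimethyloxiran-2-yl]butan-2-one | CC(=O)C(C[C@@H]1OC1(C)C)[C@H]2CC[C@](C)(Cl)[C@@H](Br)C2
F7 | step 14 | (5R)-5-bromo-3-[(1S,3S,4S)-3-bromo-4-chloro-4-methylcyclohexyl]-6-hydroxy-6-methylheptan-2-one | CC(=O)C(C[C@@H](Br)C(C)(C)O)[C@H]1CC[C@](C)(Cl)[C@@H](Br)C1
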